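**Strategy.** Everything rests on cutting the side chain between C5′ and C6′ (numbered from the resorcinol ring). The key step exploits that this is a plain CH2–CH2 link: C6′ is a primary carbon homoallylic to the C8′=C9′ Z-alkene, C5′ a primary carbon four methylenes from the benzene ring. Both are prepared as electrophiles; polarity reversal of the arene-side bromide to a Grignard reagent and copper catalysis join the C11 arylpentyl and C12 alkenol halves in one operation, with the finished Z-alkene and S-carbinol carried in intact. The precursors are MOM-protected 5-(5-bromopentyl)resorcinol and (S,Z)-11-hydroxydodec-3-enyl tosylate, built from (S)-propylene oxide and an alkyne.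

Key step: step 7

Remark: the carbinol carbon C16′ is S as read from the SMILES. Commercial 6 is racemic at its acetal carbon, so 8, 9, 11 and 12 are mixtures at that centre only; it is removed in step 4.

**Step 1**
Reactants: 1 5-bromoresorcinol
Product: 2 1-bromo-3,5-bis(methoxymethoxy)benzene
Conditions: MOMCl (2.6 equiv), i-Pr2NEt (3 equiv), CH2Cl2, 0 °C → rt
Reagents that add atoms: chloromethyl methyl ether, COCCl
Why: Base-mediated O-alkylation of both phenols with the reactive α-chloro ether (MOM protection, Williamson type) masks the acidic OH groups as acetals that tolerate Grignard and organolithium reagents.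

**Step 2**
Reactants: 2 1-bromo-3,5-bis(methoxymethoxy)benzene; 3 1,5-dibromopentane (4 equiv)
Product: 5 1-(5-bromopentyl)-3,5-bis(methoxymethoxy)benzene, via arylmagnesium bromide 4 (not isolated)
Conditions: Mg, THF, 50 °C; then added slowly to 3, Li2CuCl4 (3 mol %), THF/NMP, 0 °C → rt; aq. NH4Cl
Reagents that add atoms: magnesium, [Mg] (retained only in 4)
Why: Magnesium insertion gives the aryl Grignard reagent, which under Kochi-type copper catalysis substitutes one C–Br bond of the dibromide, the excess of 3 and the inverse addition favouring mono-alkylation.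

**Step 3**
Reactants: 6 2-(but-3-yn-1-yloxy)tetrahydro-2H-pyran; 7 1-bromo-5-chloropentane
Product: 9 2-[(9-chloronon-3-yn-1-yl)oxy]tetrahydro-2H-pyran, via lithium acetylide 8 (not isolated)
Conditions: n-BuLi, THF, −78 → 0 °C; then 7, DMPU, 0 °C → rt
Reagents that add atoms: n-butyllithium, [Li]CCCC (lithium retained only in 8)
Why: Acetylide alkylation (SN2), in which the lithium alkynide displaces bromide much faster than chloride in the dipolar cosolvent, so the chloride is kept for the next step.

**Step 4**
Reactants: 9 2-[(9-chloronon-3-yn-1-yl)oxy]tetrahydro-2H-pyran; 10 (S)-propylene oxide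
Product: 13 (S)-dodec-3-yne-1,11-diol, via alkylmagnesium chloride 11 (not isolated), via mono-THP ether 12 (not isolated)
Conditions: Mg (I2 cat.), THF, reflux; CuI (10 mol %), 10 (1.3 equiv), −30 → 0 °C; aq. NH4Cl; crude in MeOH, p-TsOH·H2O (cat.), rt
Reagents that add atoms: magnesium, [Mg] (retained only in 11)
Why: Grignard formation from the primary chloride and copper-catalysed SN2 opening of the epoxide at its unsubstituted CH2 leave the C–O stereocentre of (S)-propylene oxide untouched, so the carbinol is S, and acid methanolysis (transacetalisation) then removes the THP group.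

**Step 5**
Reactants: 13 (S)-dodec-3-yne-1,11-diol
Product: 14 (3Z,11S)-dodec-3-ene-1,11-diol
Conditions: H2 (1 atm), Lindlar catalyst, quinoline, EtOAc, rt, stopped after 1 equiv H2
Reagents that add atoms: none
Why: Lindlar semi-hydrogenation, in which syn delivery of H2 on the lead- and quinoline-poisoned palladium surface gives the Z-alkene and stops before the alkane.

**Step 6**
Reactants: 14 (3Z,11S)-dodec-3-ene-1,11-diol
Product: 15 (3Z,11S)-11-hydroxydodec-3-en-1-yl 4-methylbenzenesulfonate
Conditions: TsCl (1.05 equiv), Et3N, Me3N·HCl (10 mol %), CH2Cl2, −10 → 0 °C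
Reagents that add atoms: p-toluenesulfonyl chloride, Cc1ccc(S(=O)(=O)Cl)cc1
Why: Amine-catalysed sulfonylation is sterically governed, so with one equivalent of TsCl at low temperature the unhindered primary homoallylic hydroxyl should react well ahead of the secondary methyl carbinol.

**Step 7**
Reactants: 5 1-(5-bromopentyl)-3,5-bis(methoxymethoxy)benzene; 15 (3Z,11S)-11-hydroxydodec-3-en-1-yl 4-methylbenzenesulfonate
Product: 18 (2S,9Z)-17-[3,5-bis(methoxymethoxy)phenyl]heptadec-9-en-2-ol, via alkylmagnesium bromide 16 (not isolated), via lithium alkoxide 17 (not isolated)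
Conditions: 5, Mg, THF, 40 °C (→ 16); 15, n-BuLi (1.0 equiv), THF, −78 °C (→ 17); 16 (1.5 equiv) + 17, Li2CuCl4 (5 mol %), THF, −78 °C → rt; aq. NH4Cl
Reagents that add atoms: magnesium, [Mg] (retained only in 16); n-butyllithium, [Li]CCCC (lithium retained only in 17)
Why: Grignard reagent 16 transmetalates to copper(I) formed from Li2CuCl4, and the resulting alkyl cuprate displaces the primary tosylate of 17 by SN2 oxidative addition to a dialkylcopper(III) species that reductively eliminates the new C5′–C6′ bond. The closest known reaction type is the Kochi–Schlosser Li2CuCl4-catalysed coupling of alkylmagnesium halides with primary alkyl tosylates, long used for Z-alkenyl chains. No ring is closed and no stereocentre is created; the C2 carbinol, capped beforehand as its lithium alkoxide so that it consumes no Grignard reagent, is remote and untouched. The step needs substitution to outrun E2 elimination to the 1,3-diene and must keep the 9Z geometry. The two-electron SN2 pathway creates neither a radical nor a carbon–metal bond on the alkene-bearing half, the leaving group is homoallylic rather than allylic so SN2′ is not available, and placing the magnesium on the arene half excludes homoallyl–cyclopropylcarbinyl equilibration of the olefin. The MOM acetals are inert to Grignard and cuprate species.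

**Step 8**
Reactants: 18 (2S,9Z)-17-[3,5-bis(methoxymethoxy)phenyl]heptadec-9-en-2-ol
Product: 19 hansfordiol E
Conditions: HCl (3 M aq., cat. to 2 equiv), MeOH, 40 °C
Reagents that add atoms: none
Why: Acid-catalysed acetal methanolysis (MOM cleavage) frees both phenols, the formaldehyde unit being trapped by methanol, under conditions that should leave the isolated Z-alkene and the secondary alcohol unchanged.

**Compound list**
1 | 5-bromoresorcinol (5-bromobenzene-1,3-diol) | Oc1cc(O)cc(Br)c1 | starting material
2 | 1-bromo-3,5-bis(methoxymethoxy)benzene | COCOc1cc(Br)cc(OCOC)c1 | intermediate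
3 | 1,5-dibromopentane | BrCCCCCBr | starting material
4 | [3,5-bis(methoxymethoxy)phenyl]magnesium bromide | COCOc1cc([Mg]Br)cc(OCOC)c1 | intermediate
5 | 1-(5-bromopentyl)-3,5-bis(methoxymethoxy)benzene | COCOc1cc(CCCCCBr)cc(OCOC)c1 | intermediate
6 | 2-(but-3-yn-1-yloxy)tetrahydro-2H-pyran (racemic) | C#CCCOC1CCCCO1 | starting material
7 | 1-bromo-5-chloropentane | ClCCCCCBr | starting material
8 | lithium acetylide of 6, [4-(tetrahydro-2H-pyran-2-yloxy)but-1-yn-1-yl]lithium | [Li]C#CCCOC1CCCCO1 | intermediate
9 | 2-[(9-chloronon-3-yn-1-yl)oxy]tetrahydro-2H-pyran | ClCCCCCC#CCCOC1CCCCO1 | intermediate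
10 | (S)-propylene oxide, (S)-2-methyloxirane | C[C@H]1CO1 | starting material
11 | [9-(tetrahydro-2H-pyran-2-yloxy)non-6-yn-1-yl]magnesium chloride | Cl[Mg]CCCCCC#CCCOC1CCCCO1 | intermediate
12 | (2S)-12-(tetrahydro-2H-pyran-2-yloxy)dodec-9-yn-2-ol (both acetal epimers) | C[C@H](O)CCCCCCC#CCCOC1CCCCO1 | intermediate
13 | (S)-dodec-3-yne-1,11-diol | C[C@H](O)CCCCCCC#CCCO | intermediate
14 | (3Z,11S)-dodec-3-ene-1,11-diol | C[C@H](O)CCCCCC/C=C\CCO | intermediate
15 | (3Z,11S)-11-hydroxydodec-3-en-1-yl 4-methylbenzenesulfonate | C[C@H](O)CCCCCC/C=C\CCOS(=O)(=O)c1ccc(C)cc1 | intermediate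
16 | {5-[3,5-bis(methoxymethoxy)phenyl]pentyl}magnesium bromide | Br[Mg]CCCCCc1cc(OCOC)cc(OCOC)c1 | intermediate
17 | lithium alkoxide of 15, lithium (2S,9Z)-12-(tosyloxy)dodec-9-en-2-olate | C[C@H](O[Li])CCCCCC/C=C\CCOS(=O)(=O)c1ccc(C)cc1 | intermediate
18 | (2S,9Z)-17-[3,5-bis(methoxymethoxy)phenyl]heptadec-9-en-2-ol | C[C@H](O)CCCCCC/C=C\CCCCCCCc1cc(OCOC)cc(OCOC)c1 | intermediate
19 | hansfordiol E, 5-[(8Z,16S)-16-hydroxyheptadec-8-en-1-yl]benzene-1,3-diol | C[C@H](O)CCCCCC/C=C\CCCCCCCc1cc(O)cc(O)c1 | target

**Step count.** Total: 8 steps. Longest linear sequence: 6 steps (steps 3 to 8, from 6 and 7).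

**Steps most likely to fail**

Step 7. The cross-coupling may be outrun by E2 elimination of the homoallylic sulfonate to the conjugated diene or by homocoupling of the Grignard reagent, or turnover may stall because the alkoxide aggregates the cuprate. The fallback makes the same C5′–C6′ bond through a sulfone-stabilised carbanion instead of an organocopper species. Setting out from 5, displacement with sodium benzenesulfinate (DMF, 60 °C) should give 1-[5-(phenylsulfonyl)pentyl]-3,5-bis(methoxymethoxy)benzene F1. Its α-lithio derivative (n-BuLi, THF, −78 °C) would be alkylated with the alkoxide 17 (THF/DMPU, −78 → 0 °C) to (2S,9Z)-17-[3,5-bis(methoxymethoxy)phenyl]-13-(phenylsulfonyl)heptadec-9-en-2-ol F2, as a mixture of C13 epimers. Reductive desulfonylation (Na/Hg, Na2HPO4, MeOH, −20 °C, or Mg, MeOH) comes back to the route at 18. The transient C5′ radical is of the pent-4-enyl type and should not add to the alkene at a competitive rate, so the Z geometry is expected to hold.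

Step 6. Sulfonylation may also take place at the secondary hydroxyl, giving bis-tosylate, and chloride may displace the tosylate once formed. The fallback separates the two hydroxyls by protecting-group logic. Setting out from 14, both hydroxyls would be silylated (TBSCl, imidazole, DMF) to (3Z,11S)-1,11-bis(tert-butyldimethylsilyloxy)dodec-3-ene F3. The primary silyl ether is then cleaved selectively (CSA cat., MeOH/CH2Cl2, 0 °C) to (3Z,11S)-11-(tert-butyldimethylsilyloxy)dodec-3-en-1-ol F4. Tosylation (TsCl, pyridine) gives (3Z,11S)-11-(tert-butyldimethylsilyloxy)dodec-3-en-1-yl 4-methylbenzenesulfonate F5. Coupling of F5 with 16 under the copper conditions of step 7, without n-BuLi, should give tert-butyl{[(2S,9Z)-17-[3,5-bis(methoxymethoxy)phenyl]heptadec-9-en-2-yl]oxy}dimethylsilane F6. The conditions of step 8 then remove the silyl and MOM groups together, coming back to the route at 19.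

Step 2. The dibromide may be alkylated at both ends, the aryl Grignard reagent may homocouple to the biaryl, and the sp2–sp3 coupling may be slow. The fallback builds the chain by sp2–sp coupling and reduction. Setting out from 2, Sonogashira coupling with pent-4-yn-1-ol (Pd(PPh3)2Cl2, CuI, Et3N, 60 °C) should give 5-[3,5-bis(methoxymethoxy)phenyl]pent-4-yn-1-ol F7. Hydrogenation (H2, Pd/C, EtOAc) gives 5-[3,5-bis(methoxymethoxy)phenyl]pentan-1-ol F8, and an Appel reaction (CBr4, PPh3, CH2Cl2, 0 °C) comes back to the route at 5.

**Further compounds**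
F1 | step 7 | 1-[5-(phenylsulfonyl)pentyl]-3,5-bis(methoxymethoxy)benzene | COCOc1cc(CCCCCS(=O)(=O)c2ccccc2)cc(OCOC)c1
F2 | step 7 | (2S,9Z)-17-[3,5-bis(methoxymethoxy)phenyl]-13-(phenylsulfonyl)heptadec-9-en-2-ol (C13 epimers) | C[C@H](O)CCCCCC/C=C\CCC(CCCCc1cc(OCOC)cc(OCOC)c1)S(=O)(=O)c1ccccc1
F3 | step 6 | (3Z,11S)-1,11-bis(tert-butyldimethylsilyloxy)dodec-3-ene | C[C@H](O[Si](C)(C)C(C)(C)C)CCCCCC/C=C\CCO[Si](C)(C)C(C)(C)C
F4 | step 6 | (3Z,11S)-11-(tert-butyldimethylsilyloxy)dodec-3-en-1-ol | C[C@H](O[Si](C)(C)C(C)(C)C)CCCCCC/C=C\CCO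
F5 | step 6 | (3Z,11S)-11-(tert-butyldimethylsilyloxy)dodec-3-en-1-yl 4-methylbenzenesulfonate | C[C@H](O[Si](C)(C)C(C)(C)C)CCCCCC/C=C\CCOS(=O)(=O)c1ccc(C)cc1
F6 | step 6 | tert-butyl{[(2S,9Z)-17-[3,5-bis(methoxymethoxy)phenyl]heptadec-9-en-2-yl]oxy}dimethylsilane | C[C@H](O[Si](C)(C)C(C)(C)C)CCCCCC/C=C\CCCCCCCc1cc(OCOC)cc(OCOC)c1
F7 | step 2 | 5-[3,5-bis(methoxymethoxy)phenyl]pent-4-yn-1-ol | OCCCC#Cc1cc(OCOC)cc(OCOC)c1
F8 | step 2 | 5-[3,5-bis(methoxymethoxy)phenyl]pentan-1-ol | OCCCCCc1cc(OCOC)cc(OCOC)c1
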